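## The problem

The target 12 is a crossed dimer of two styrylpyranones. Ring A, a 2,3-dihydrofuran (O1, C2, C3, C3a, C7a), is fused through C3a–C7a to ring B, a 2-pyranone (C4 carbonyl, O5, C6, C7) that carries the (E)-4-hydroxystyryl group at C6. C3 carries, through its C6, a second and free 4-hydroxy-2-pyranone (ring C), and C2 carries the catechol ring D.

The feature that opens the structure is this: O1–C7a=C3a of ring A is the enolised 1,3-dicarbonyl unit O4–C4=C3 of a 4-hydroxy-6-styryl-2-pyranone, and C3–C2 are the two alkene carbons of a second styrylpyranone. They are joined so that the pyranone carbon C3a is bonded to the alkene carbon next to ring C and the enol oxygen O1 to the benzylic carbon, which lies para to an oxygen of ring D. Two bonds between C3/O4 of one pyranone and the alkene of the other therefore make ring A, and the para oxygen can carry the charge that this union places on C2.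

Both halves contain an enol and a styryl alkene, so the union must be cross-selective (which half supplies C3/O4 and which the alkene) and regioselective (carbon to the alkene carbon next to ring C, oxygen to the benzylic carbon). There are only two stereocentres, C2 and C3, contiguous, trans and (2S,3S), and nothing else in the molecule from which their absolute configuration could be relayed; it must come from a reagent or catalyst when ring A is made.

The two centres are unequal. C2 is a para-hydroxybenzylic ether of a vinylogous acid and can ionise; C3–H is vinylogously acidic through ring C. If one epimerises, the other restores the trans isomer of the same enantiomeric series, but opening of ring A to the achiral alkene isomer erases both. C3 is therefore the centre to set, and C2 can follow it. The catechol (oxidation), the acidic enol of ring C, two lactones (hydroxide, amines), two styryl alkenes and the benzylic C2–O1 bond (no hydrogenolysis, no strong acid) limit what may be done once ring A exists, and the four hydroxyl groups should be released together under mild conditions.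

## Retrosynthesis

**12 to 11.** The last disconnection removes four protecting groups: three aryl O–Si bonds and one enol O–acyl bond. In 11 the phenols are tert-butyldimethylsilyl ethers, which keep rings D and E electron-rich, and the enol of ring C is a pivalate, which makes ring C electron-poor. Both types are cleaved in one basic methanolysis, so no hydrogenolysis, fluoride base or strong acid touches ring A. The forward step must leave C2, C3, the lactones and the alkenes alone.

**11 to 5 and 10 (key disconnection).** The bonds C3a–C3 and O1–C2 of ring A are cut together. Cutting only C2–C3 or only O1–C2 would leave the whole carbon skeleton to be assembled first; this double cut divides 11 into two flat, achiral styrylpyranones of equal size, both derived from lactone 1. The dicarbonyl carbon C3 of the ring B half must act as an electrophile. Biosynthesis presumably achieves this by oxidation of the enol; here the same carbon carries a diazo group (5), so only this half can take the role and a chiral dirhodium catalyst is present when the first bond forms. The alkene partner 10 is polarised by ring D (donor) and ring C (acceptor). The forward reaction must bond C3 of 5 to the alkene carbon C-a (next to ring C) and O4 of 5 to the benzylic carbon C-b, on one face of C-a, with ring closure trans.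

**5 to 4.** The C=N2 bond is cut. Diazo transfer to the acidic enol of 4 installs it in one step without touching the styryl alkene or the silyl ether, and 4 is the simplest precursor that already holds all carbons of rings B and E.

**4 to 1 and 2.** The styryl C=C bond is cut. Lactone 1 offers its 6-methyl group as a nucleophile (as the dianion), and aldehyde 2 brings ring E already silylated; the aldol adduct 3 is dehydrated without isolation. This is shorter than building the pyranone around a cinnamoyl unit, and the forward step must give the (E)-alkene, which is the thermodynamic outcome.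

**10 to 9.** The enol O–acyl bond is cut. Acylation of 9 comes last in this branch because the enol ester would not survive the strong base used to make the styryl bond.

**9 to 1 and 7, and 7 to 6.** The same styryl disconnection as for 4 leads to lactone 1 and aldehyde 7 (via aldol adduct 8). Aldehyde 7 is the bis-silyl ether of commercial 3,4-dihydroxybenzaldehyde 6. Both halves of the target thus come from one lactone and two hydroxybenzaldehydes.

## Roads not taken

Alternative 1: The most obvious plan cuts the same two bonds but joins unprotected hispidin A1 and bisnoryangonin A2 directly with a one-electron oxidant (Ag2O, FeCl3, Mn(OAc)3) or a peroxidase and H2O2. Each partner has both an enol and a styryl alkene, so nothing decides the roles. The target would be accompanied by its crossed isomer A3 (roles exchanged), by homodimers such as A4 from A1, and by products of catechol oxidation, and it would be racemic with no handle for resolution. The chosen plan keeps this bond construction but assigns the roles through the diazo group and the enol pivalate and places a chiral catalyst at the first bond-forming event.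

Alternative 2: A cut of C2–C3 alone leads to the diazo ester A5, whose rhodium carbenoid would insert into the benzylic C–H bond of its own 4-benzyloxy group under Rh2(PTTL)4 (dirhodium tetrakis[N-phthaloyl-tert-leucinate], whichever enantiomer gives the (2S,3R) insertion product). This is a reaction type with good enantiocontrol, and it would give the cis ester A6. However, A5 must be built linearly (O-benzylation, C3 iodination, palladium-catalysed diazoacetate coupling). After the key step, ring C must still be built from the ester and the styryl group attached by a base-mediated condensation. All of this happens next to a C3–H that is alpha to a carbonyl group and beta to a vinylogous carboxylate leaving group. The sequence would be about twice as long, linear, and its key step makes one bond in a small fragment instead of uniting the two halves.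

Alternative 3: A cut of O1–C2 alone leads to the achiral alkene A7, the ring-opened isomer of 11, to be closed by an enantioselective intramolecular oxa-Michael addition. A7 already contains the whole skeleton and would itself need a cross-coupling of a 3-metallated pyranone with an alpha-halogenated styrylpyranone. The closure is 5-endo-trig, and C3 would be set by a proton transfer outside catalyst control. The closure is also reversible under the basic conditions it needs, which is the racemisation pathway the chosen plan avoids.

Key step: step 6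

Assumption: the sense of induction of Rh2(TCPTTL)4 in step 6 cannot be predicted from precedent. Which of the two mirror-image catalysts from tert-leucine gives the (2S,3S) series is to be established on the first run.

## Steps

Step 1
Reactants: 1 4-hydroxy-6-methyl-2H-pyran-2-one (triacetic acid lactone); 2 4-[(tert-butyldimethylsilyl)oxy]benzaldehyde
Product: 4 4-hydroxy-6-[(E)-2-{4-[(tert-butyldimethylsilyl)oxy]phenyl}ethenyl]-2H-pyran-2-one, via racemic aldol adduct 3 (not isolated)
Conditions: LiN(iPr)2 (2.2 equiv), THF, −78 °C; 2, −78 °C; AcOH quench; crude 3, TsOH·H2O (cat.), toluene, 70 °C, dilute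
Reagents that add atoms: none
Why: The dianion of 1 reacts with aldehydes at the 6-methyl carbon (aldol addition), and the para-silyloxybenzylic alcohol 3 loses water under acid catalysis (E1) to the conjugated, thermodynamically preferred (E)-alkene; the aryl silyl ether tolerates cold amide base and catalytic acid.

Step 2
Reactants: 4 4-hydroxy-6-[(E)-2-{4-[(tert-butyldimethylsilyl)oxy]phenyl}ethenyl]-2H-pyran-2-one
Product: 5 3-diazo-6-[(E)-2-{4-[(tert-butyldimethylsilyl)oxy]phenyl}ethenyl]-2H-pyran-2,4(3H)-dione
Conditions: 4-acetamidobenzenesulfonyl azide, Et3N, MeCN, 0 °C to rt, dark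
Reagents that add atoms: 4-acetamidobenzenesulfonyl azide, CC(=O)Nc1ccc(cc1)S(=O)(=O)N=[N+]=[N-]
Why: Regitz diazo transfer to the acidic C3 of a cyclic 1,3-dicarbonyl compound, well known for 4-hydroxy-2-pyranones; the alkene and the silyl ether are inert to the sulfonyl azide at room temperature.

Step 3
Reactants: 6 3,4-dihydroxybenzaldehyde
Product: 7 3,4-bis[(tert-butyldimethylsilyl)oxy]benzaldehyde
Conditions: TBSCl (2.4 equiv), imidazole, DMF, rt
Reagents that add atoms: tert-butyldimethylsilyl chloride, CC(C)(C)[Si](C)(C)Cl
Why: Standard imidazole-promoted silylation of both phenols; the aldehyde is untouched.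

Step 4
Reactants: 1 4-hydroxy-6-methyl-2H-pyran-2-one; 7 3,4-bis[(tert-butyldimethylsilyl)oxy]benzaldehyde
Product: 9 6-[(E)-2-{3,4-bis[(tert-butyldimethylsilyl)oxy]phenyl}ethenyl]-4-hydroxy-2H-pyran-2-one, via racemic aldol adduct 8 (not isolated)
Conditions: LiN(iPr)2 (2.2 equiv), THF, −78 °C; 7, −78 °C; AcOH quench; crude 8, TsOH·H2O (cat.), toluene, 70 °C, dilute
Reagents that add atoms: none
Why: Same aldol addition of the dianion of 1 and acid-catalysed dehydration as in step 1; the second silyloxy group makes the benzylic alcohol 8 ionise still more readily, and quenching at low temperature prevents silyl migration.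

Step 5
Reactants: 9 6-[(E)-2-{3,4-bis[(tert-butyldimethylsilyl)oxy]phenyl}ethenyl]-4-hydroxy-2H-pyran-2-one
Product: 10 6-[(E)-2-{3,4-bis[(tert-butyldimethylsilyl)oxy]phenyl}ethenyl]-2-oxo-2H-pyran-4-yl 2,2-dimethylpropanoate
Conditions: pivaloyl chloride, Et3N, CH2Cl2, 0 °C (no DMAP)
Reagents that add atoms: pivaloyl chloride, CC(C)(C)C(=O)Cl
Why: 4-Hydroxy-2-pyranones are O-acylated kinetically by acyl chlorides and a tertiary amine; leaving out a nucleophilic catalyst avoids O-to-C acyl migration, and the bulky pivalate is stable to chromatography.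

Step 6
Reactants: 5 3-diazo-6-[(E)-2-{4-[(tert-butyldimethylsilyl)oxy]phenyl}ethenyl]-2H-pyran-2,4(3H)-dione; 10 6-[(E)-2-{3,4-bis[(tert-butyldimethylsilyl)oxy]phenyl}ethenyl]-2-oxo-2H-pyran-4-yl 2,2-dimethylpropanoate
Product: 11 6-[(2S,3S)-2-{3,4-bis[(tert-butyldimethylsilyl)oxy]phenyl}-6-[(E)-2-{4-[(tert-butyldimethylsilyl)oxy]phenyl}ethenyl]-4-oxo-2,3-dihydro-4H-furo[3,2-c]pyran-3-yl]-2-oxo-2H-pyran-4-yl 2,2-dimethylpropanoate
Conditions: Rh2(TCPTTL)4 (dirhodium tetrakis[N-tetrachlorophthaloyl-tert-leucinate], 2 mol%) of the handedness that delivers (2S,3S)-11, 10 (2 equiv, excess recovered), 4 Å MS, PhCF3, 40 °C, 5 added over 6 h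
Reagents that add atoms: none
Why: Proposed new method: The catalyst extrudes N2 from 5 to give an electrophilic rhodium carbenoid at C3 of the pyran-2,4-dione, which attacks C-a of 10 (the alkene carbon next to ring C, the nucleophilic end of this donor–acceptor alkene) so that the charge develops at benzylic C-b under the para-silyloxy group; release of rhodium leaves the pyranone 4-olate, whose O4 captures C-b. The closest known reaction type is the formal [3+2] cycloaddition of cyclic 2-diazo-1,3-dicarbonyl compounds (and the Mn(OAc)3-mediated oxidative cycloaddition of the parent enols) with styrenes to 2-aryl-2,3-dihydrofurans, extended here to an internal, pyranone-conjugated alkene and to catalyst control of absolute configuration. Ring A is the only ring closed, by 5-exo-trig capture of the quinone-methide-like cation at C-b by O4. C3 (S) is created in the C3a–C3 bond-forming event while the carbenoid carbon is still bound to the chiral dirhodium core, whose tert-leucinate ligands select the enantiotopic face of C-a; with terminal styrenes, by contrast, the only stereocentre arises in the later, possibly metal-free ring closure. C2 (S) follows from C3, because O4 adds to the benzylic cation anti to the pyranonyl group, and the trans isomer is also the thermodynamic one, reachable from any cis isomer by reversible C2–O1 ionisation with C3 retained. The step needs chemoselectivity for the alkene of 10 over the styryl alkene of 5 (deactivated by the diazodione and kept dilute by slow addition into excess 10), over ring C of 10 (deactivated as the enol pivalate), and for closure through O4 instead of the lactone oxygen O2 (O4 is the more nucleophilic enolate terminus and gives the 2-pyranone).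

Step 7
Reactants: 11 6-[(2S,3S)-2-{3,4-bis[(tert-butyldimethylsilyl)oxy]phenyl}-6-[(E)-2-{4-[(tert-butyldimethylsilyl)oxy]phenyl}ethenyl]-4-oxo-2,3-dihydro-4H-furo[3,2-c]pyran-3-yl]-2-oxo-2H-pyran-4-yl 2,2-dimethylpropanoate
Product: 12 (2S,3S)-2-(3,4-dihydroxyphenyl)-3-(4-hydroxy-2-oxo-2H-pyran-6-yl)-6-[(E)-2-(4-hydroxyphenyl)ethenyl]-2,3-dihydro-4H-furo[3,2-c]pyran-4-one
Conditions: K2CO3 (excess), degassed MeOH, 0 °C to rt, argon; then 1 M HCl to pH 3; reversed-phase chromatography
Reagents that add atoms: none
Why: Carbonate in methanol cleaves the enol pivalate (a vinylogous mixed anhydride) within minutes and the three aryl silyl ethers more slowly, a standard transesterification and phenolic desilylation. Once ring C is an enolate, C3–H is no longer acidic, and opening of ring A by beta-elimination is the reverse of a 5-endo-trig closure and stereoelectronically poor, so C2 and C3 should be retained; exclusion of air protects the catechol.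

## Compound list

1 | 4-hydroxy-6-methyl-2H-pyran-2-one | Cc1cc(O)cc(=O)o1 | starting material
2 | 4-[(tert-butyldimethylsilyl)oxy]benzaldehyde | O=Cc1ccc(O[Si](C)(C)C(C)(C)C)cc1 | starting material
3 | 4-hydroxy-6-{2-hydroxy-2-[4-(tert-butyldimethylsilyloxy)phenyl]ethyl}-2H-pyran-2-one (racemic) | O=c1cc(O)cc(CC(O)c2ccc(O[Si](C)(C)C(C)(C)C)cc2)o1 | intermediate
4 | 4-hydroxy-6-[(E)-2-{4-[(tert-butyldimethylsilyl)oxy]phenyl}ethenyl]-2H-pyran-2-one | O=c1cc(O)cc(/C=C/c2ccc(O[Si](C)(C)C(C)(C)C)cc2)o1 | intermediate
5 | 3-diazo-6-[(E)-2-{4-[(tert-butyldimethylsilyl)oxy]phenyl}ethenyl]-2H-pyran-2,4(3H)-dione | [N-]=[N+]=C1C(=O)C=C(/C=C/c2ccc(O[Si](C)(C)C(C)(C)C)cc2)OC1=O | intermediate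
6 | 3,4-dihydroxybenzaldehyde | O=Cc1ccc(O)c(O)c1 | starting material
7 | 3,4-bis[(tert-butyldimethylsilyl)oxy]benzaldehyde | O=Cc1ccc(O[Si](C)(C)C(C)(C)C)c(O[Si](C)(C)C(C)(C)C)c1 | intermediate
8 | 6-{2-[3,4-bis(tert-butyldimethylsilyloxy)phenyl]-2-hydroxyethyl}-4-hydroxy-2H-pyran-2-one (racemic) | O=c1cc(O)cc(CC(O)c2ccc(O[Si](C)(C)C(C)(C)C)c(O[Si](C)(C)C(C)(C)C)c2)o1 | intermediate
9 | 6-[(E)-2-{3,4-bis[(tert-butyldimethylsilyl)oxy]phenyl}ethenyl]-4-hydroxy-2H-pyran-2-one | O=c1cc(O)cc(/C=C/c2ccc(O[Si](C)(C)C(C)(C)C)c(O[Si](C)(C)C(C)(C)C)c2)o1 | intermediate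
10 | 6-[(E)-2-{3,4-bis[(tert-butyldimethylsilyl)oxy]phenyl}ethenyl]-2-oxo-2H-pyran-4-yl 2,2-dimethylpropanoate | O=c1cc(OC(=O)C(C)(C)C)cc(/C=C/c2ccc(O[Si](C)(C)C(C)(C)C)c(O[Si](C)(C)C(C)(C)C)c2)o1 | intermediate
11 | 6-[(2S,3S)-2-{3,4-bis[(tert-butyldimethylsilyl)oxy]phenyl}-6-[(E)-2-{4-[(tert-butyldimethylsilyl)oxy]phenyl}ethenyl]-4-oxo-2,3-dihydro-4H-furo[3,2-c]pyran-3-yl]-2-oxo-2H-pyran-4-yl 2,2-dimethylpropanoate | O=c1cc(OC(=O)C(C)(C)C)cc([C@H]2c3c(cc(/C=C/c4ccc(O[Si](C)(C)C(C)(C)C)cc4)oc3=O)O[C@@H]2c2ccc(O[Si](C)(C)C(C)(C)C)c(O[Si](C)(C)C(C)(C)C)c2)o1 | intermediate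
12 | (2S,3S)-2-(3,4-dihydroxyphenyl)-3-(4-hydroxy-2-oxo-2H-pyran-6-yl)-6-[(E)-2-(4-hydroxyphenyl)ethenyl]-2,3-dihydro-4H-furo[3,2-c]pyran-4-one | O=c1cc(O)cc([C@H]2c3c(cc(/C=C/c4ccc(O)cc4)oc3=O)O[C@@H]2c2ccc(O)c(O)c2)o1 | target

## Step count and risk

Total: 7 steps. Longest linear sequence: 5 steps (steps 3, 4, 5, 6, 7, from 6). The second branch (steps 1 and 2) joins at step 6.

**Step 6 (key step, proposed new method).** Three things are most likely to go wrong:
- The pyranone-conjugated alkene may be too weak a nucleophile, so that the carbenoid is consumed by attack on the arene rings or by adventitious water.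
- Facial selectivity at C-a may be poor, since high enantiocontrol has not been shown for cyclic diazodione carbenoids.
- The ring may partly close through the lactone oxygen O2, or the zwitterion may lose a proton to give the ring-opened alkene.

The fallback uses known chemistry and sets out from 4 and 9. Enol 9 is acylated with (1S)-camphanic chloride and Et3N in place of pivaloyl chloride to give the (1S,4R)-camphanoyl ester F1. Enol 4 is then added oxidatively to F1 (in excess) with Mn(OAc)3·2H2O in AcOH at 40 °C, the established radical dihydrofuran annulation of cyclic 1,3-dicarbonyl compounds with aryl alkenes, which is trans-selective and has the same regiochemistry. It should give the (2S,3S)-configured camphanate adduct F2 together with its (2R,3R)-configured diastereomer F3. These are diastereomers and are to be separated by chromatography or crystallisation. F2 is then subjected to the conditions of step 7, which cleave the camphanate like the pivalate, and the route is rejoined at 12.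

**Step 4.** The aldol addition may stall because the dianion of 1 is poorly soluble, the ortho-disposed silyl groups may migrate or be lost, and during the acid dehydration the benzylic cation may alkylate the enol of another molecule instead of losing a proton. Step 1 runs the same chemistry on the less hindered aldehyde 2 and is judged safer. The fallback sets out from 7 and builds the pyranone around the preformed alkene. A Horner–Wadsworth–Emmons reaction with diethyl [2-(methoxy(methyl)amino)-2-oxoethyl]phosphonate and NaH gives the (E)-configured Weinreb amide F4. Acylation of 2,2,6-trimethyl-4H-1,3-dioxin-4-one (as its lithium dienolate, LiN(SiMe3)2, THF, −78 °C) with F4 gives the keto-dioxinone F5. Thermolysis in toluene at 110 °C releases acetone and cyclises the acylketene to 9, where the route is rejoined.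

**Step 7.** During the hours needed for desilylation in basic methanol, the catechol may oxidise and ring A may slowly epimerise or open. The fallback sets out from 11 and separates the two deprotections. HF·pyridine in THF at 0 °C removes the three silyl groups under mildly acidic conditions to give the enol pivalate triphenol F6. A brief, buffered methanolysis (NH4OAc, MeOH, rt) then removes the pivalate and gives 12.

**Step 2.** Diazo transfer itself is reliable, but the extended diazodione 5 may be light- and heat-sensitive and decompose during isolation. The fallback sets out from 4. PhI(OAc)2 and Na2CO3 in CH2Cl2 at 0 °C give the phenyliodonium ylide F7. Such ylides of cyclic 1,3-diones are established carbenoid precursors that react at lower temperature, and F7 is used directly with 10 and the dirhodium catalyst of step 6 to rejoin the route at 11.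

## Further compounds

F1 | step 6 | 6-[(E)-2-{3,4-bis[(tert-butyldimethylsilyl)oxy]phenyl}ethenyl]-2-oxo-2H-pyran-4-yl (1S,4R)-4,7,7-trimethyl-3-oxo-2-oxabicyclo[2.2.1]heptane-1-carboxylate | O=c1cc(OC(=O)[C@@]23CC[C@@](C)(C(=O)O2)C3(C)C)cc(/C=C/c2ccc(O[Si](C)(C)C(C)(C)C)c(O[Si](C)(C)C(C)(C)C)c2)o1
F2 | step 6 | (1S,4R)-camphanate analogue of 11 with (2S,3S) configuration in ring A | O=c1cc(OC(=O)[C@@]23CC[C@@](C)(C(=O)O2)C3(C)C)cc([C@H]2c3c(cc(/C=C/c4ccc(O[Si](C)(C)C(C)(C)C)cc4)oc3=O)O[C@@H]2c2ccc(O[Si](C)(C)C(C)(C)C)c(O[Si](C)(C)C(C)(C)C)c2)o1
F3 | step 6 | (1S,4R)-camphanate diastereomer with (2R,3R) configuration in ring A | O=c1cc(OC(=O)[C@@]23CC[C@@](C)(C(=O)O2)C3(C)C)cc([C@@H]2c3c(cc(/C=C/c4ccc(O[Si](C)(C)C(C)(C)C)cc4)oc3=O)O[C@H]2c2ccc(O[Si](C)(C)C(C)(C)C)c(O[Si](C)(C)C(C)(C)C)c2)o1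
F4 | step 4 | (E)-3-{3,4-bis[(tert-butyldimethylsilyl)oxy]phenyl}-N-methoxy-N-methylprop-2-enamide | CON(C)C(=O)/C=C/c1ccc(O[Si](C)(C)C(C)(C)C)c(O[Si](C)(C)C(C)(C)C)c1
F5 | step 4 | 6-[(E)-4-{3,4-bis[(tert-butyldimethylsilyl)oxy]phenyl}-2-oxobut-3-en-1-yl]-2,2-dimethyl-4H-1,3-dioxin-4-one | CC1(C)OC(CC(=O)/C=C/c2ccc(O[Si](C)(C)C(C)(C)C)c(O[Si](C)(C)C(C)(C)C)c2)=CC(=O)O1
F6 | step 7 | 6-[(2S,3S)-2-(3,4-dihydroxyphenyl)-6-[(E)-2-(4-hydroxyphenyl)ethenyl]-4-oxo-2,3-dihydro-4H-furo[3,2-c]pyran-3-yl]-2-oxo-2H-pyran-4-yl 2,2-dimethylpropanoate | O=c1cc(OC(=O)C(C)(C)C)cc([C@H]2c3c(cc(/C=C/c4ccc(O)cc4)oc3=O)O[C@@H]2c2ccc(O)c(O)c2)o1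
F7 | step 2 | phenyliodonium ylide of 4: 6-[(E)-2-{4-[(tert-butyldimethylsilyl)oxy]phenyl}ethenyl]-2-oxo-3-(phenyliodonio)-2H-pyran-4-olate | [O-]C1=C([I+]c2ccccc2)C(=O)OC(/C=C/c2ccc(O[Si](C)(C)C(C)(C)C)cc2)=C1
A1 | alternative 1 | hispidin, 6-[(E)-2-(3,4-dihydroxyphenyl)ethenyl]-4-hydroxy-2H-pyran-2-one | O=c1cc(O)cc(/C=C/c2ccc(O)c(O)c2)o1
A2 | alternative 1 | bisnoryangonin, 4-hydroxy-6-[(E)-2-(4-hydroxyphenyl)ethenyl]-2H-pyran-2-one | O=c1cc(O)cc(/C=C/c2ccc(O)cc2)o1
A3 | alternative 1 | crossed isomer with exchanged roles, trans-6-[(E)-2-(3,4-dihydroxyphenyl)ethenyl]-3-(4-hydroxy-2-oxo-2H-pyran-6-yl)-2-(4-hydroxyphenyl)-2,3-dihydro-4H-furo[3,2-c]pyran-4-one (racemic, one enantiomer drawn) | O=c1cc(O)cc([C@H]2c3c(cc(/C=C/c4ccc(O)c(O)c4)oc3=O)O[C@@H]2c2ccc(O)cc2)o1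
A4 | alternative 1 | homodimer of A1, trans-2-(3,4-dihydroxyphenyl)-6-[(E)-2-(3,4-dihydroxyphenyl)ethenyl]-3-(4-hydroxy-2-oxo-2H-pyran-6-yl)-2,3-dihydro-4H-furo[3,2-c]pyran-4-one (racemic, one enantiomer drawn) | O=c1cc(O)cc([C@H]2c3c(cc(/C=C/c4ccc(O)c(O)c4)oc3=O)O[C@@H]2c2ccc(O)c(O)c2)o1
A5 | alternative 2 | methyl 2-[4-({3,4-bis[(tert-butyldimethylsilyl)oxy]phenyl}methoxy)-6-methyl-2-oxo-2H-pyran-3-yl]-2-diazoacetate | COC(=O)C(=[N+]=[N-])c1c(OCc2ccc(O[Si](C)(C)C(C)(C)C)c(O[Si](C)(C)C(C)(C)C)c2)cc(C)oc1=O
A6 | alternative 2 | methyl (2S,3R)-2-{3,4-bis[(tert-butyldimethylsilyl)oxy]phenyl}-6-methyl-4-oxo-2,3-dihydro-4H-furo[3,2-c]pyran-3-carboxylate (cis) | COC(=O)[C@@H]1c2c(cc(C)oc2=O)O[C@@H]1c1ccc(O[Si](C)(C)C(C)(C)C)c(O[Si](C)(C)C(C)(C)C)c1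
A7 | alternative 3 | 6-[2-{3,4-bis[(tert-butyldimethylsilyl)oxy]phenyl}-1-{4-hydroxy-2-oxo-6-[(E)-2-{4-[(tert-butyldimethylsilyl)oxy]phenyl}ethenyl]-2H-pyran-3-yl}ethenyl]-2-oxo-2H-pyran-4-yl 2,2-dimethylpropanoate (E/Z mixture at the trisubstituted alkene) | O=c1cc(OC(=O)C(C)(C)C)cc(C(=Cc2ccc(O[Si](C)(C)C(C)(C)C)c(O[Si](C)(C)C(C)(C)C)c2)c2c(O)cc(/C=C/c3ccc(O[Si](C)(C)C(C)(C)C)cc3)oc2=O)o1
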